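Its constants are assumed; the flask was simulated.

The ratio 0.34 set my plan: at the start of teal, the forward step to adduct used starting material at that fraction of the rate of the quench by protic impurity.

    starting material + reagent ⇌ adduct (K1 = 24 L mol⁻¹, k1 = 0.23 L mol⁻¹ min⁻¹)
    adduct → product (k2 = 0.0063 min⁻¹)
    starting material + protic impurity → quenched substrate (k3 = 7.0 L mol⁻¹ min⁻¹)

| setting | teal | red | green | violet | blue |
|---|---|---|---|---|---|
| starting material | 0.0050 M | 0.010 M | 0.020 M | 0.040 M | 0.080 M |
| reagent | 0.0210 M | 0.0210 M | 0.0210 M | 0.0210 M | 0.0210 M |
| protic impurity | 2.00 mM | 2.00 mM | 2.00 mM | 2.00 mM | 2.00 mM |
| time | 3.0 d | 3.0 d | 3.0 d | 3.0 d | 3.0 d |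

- amount of product at the end, in percent of the starting material charged for teal, red, green, violet, blue, in this order
- how the row runs (falls, then rises / rises, then falls / falls all the way / hardly changes / rises all the way)

- "hardly changes" means that all values lie within two and a half points (for a concentration: within two and a half percent of the largest)
- run time (teal): 3.0 d

- I had to choose the charge for the next run, so I counted the toll first. Green's protic impurity had a lifetime of 7.14 min at the charged [starting material], far shorter than the run. So I took 2.00 mM off green's charge, which left 18.0 mM usable.
- Green's ceiling was therefore 90.0% and red's was 80.0%. Violet's was 52.5%, with reagent as the limiting reagent. Green looked best, but it had to get there in time.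
- The adduct lived 63.0 min, much shorter than the run. So I held it steady, and this gave an effective constant of 0.0912 L mol⁻¹ min⁻¹ for product formation.
- With reagent in excess in green, I had [starting material]/[reagent] falling exponentially, at a pace of that constant times the excess of reagent, 3.00 mM.
- Green's count of tail half-lives, the times that ratio halves in the run (effective constant times excess times run time, over ln two), was 1.71. That is few.
- I reckoned that the ratio in green would fall from 0.857 to 0.263. By that estimate, 1.07 mM of starting material would remain, and product would reach 84.7% of green's charge.
- Even short of its ceiling, green beat red's ceiling. So I chose green, with the remaining [starting material] as the thing to watch.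
- The forecast gave 59.8%, 79.4%, 83.5%, 52.4% and 26.2%, a row that rises, then falls, and said of green that “reagent excess is only 3 mM, so the tail is slow”.
- The simulation gave 59.9%, 79.4%, 83.6%, 52.4% and 26.2%, a row that rises, then falls. Green ended with 6.02% of its starting material still there, against my 5.35%. Violet had starting material in excess by 17.0 mM, so with the ratio turned over to [reagent]/[starting material], my count for violet was 9.67 tail half-lives, more than green's. Violet's reagent stood at 0.15% of its charge at the end.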